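**Plan**
1. Numbering as a tetralin: C1 carries aryl ring C, C2 and C3 carry the CH2OH groups, C4 is CH2, C4a/C8a are the fusion atoms, and ring A has OMe at C6 and OH at C7 and C8. The target is (1S,2R,3S), that is 1,2-trans and 2,3-cis.
2. Enabling feature: the free C7,C8 catechol of ring A beside the C6 methyl ether is the aromatic bis-enol of an ene-1,2-dione. Ring A can therefore enter as 3-methoxy-1,2-benzoquinone, reacting at its one unsubstituted double bond (the future C4a–C8a).
3. Cuts: first the exocyclic bonds C2–CH2OH and C3–CH2OH (back through a cis-fused cyclobutanone to a C2=C3 alkene plus a ketene). Then C1–C8a and C4–C4a together (Diels–Alder), and last the C1=C2 bond of the diene (olefination of the ring C aldehyde).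
4. Forward: rings A and C are bought. Ring B is closed by the (4+2) addition and ring A re-aromatises by enolization. A temporary four-membered ring is fused onto C2–C3 by (2+2) addition and cut between its two ketene carbons, passing through a γ-lactone to the diol.
5. Stereochemistry: C1 comes from the bis(oxazoline)–Cu(OTf)2 catalyst (quinone face plus endo approach of the E diene). C2 and C3 come from suprafacial ketene addition to the face opposite the pseudoaxial C1 aryl group.

Key step: step 3

Assumption: t-Bu-box, 2,2'-(propane-2,2-diyl)bis(4-tert-butyl-4,5-dihydro-1,3-oxazole), is used as the enantiomer that opens the quinone face leading to (S)-C1. No precedent fixes the sense of induction for an o-quinone, and the two ligand enantiomers are equally available.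
Assumption: in the ketene addition the carbonyl carbon is drawn on C3, the less hindered alkene carbon, where the leading bond should form. The other orientation only exchanges the two ketene carbons, runs through the same steps and ends in the same diol, so regioisomers need not be separated.

Step 1
Reactants: 1 3,4,5-trimethoxybenzaldehyde
Product: 2 (E)-1-(3,4,5-trimethoxyphenyl)buta-1,3-diene
Conditions: diethyl allylphosphonate, n-BuLi, THF, −78 °C; then 1; then HMPA, −78 °C to rt
Reagents that add atoms: diethyl allylphosphonate, C=CCP(=O)(OCC)OCC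
Why: Horner–Wadsworth–Emmons olefination through α-attack of the lithiated allylphosphonate on an aromatic aldehyde, in which elimination from the equilibrated β-oxido phosphonate should give the terminal diene with the E styrenyl double bond.

Step 2
Reactants: 3 3-methoxycatechol
Product: 4 3-methoxy-1,2-benzoquinone
Conditions: Ag2O, anhydrous Na2SO4, CH2Cl2, 0 °C, dark; filtered through Celite under argon, solution used at once
Reagents that add atoms: none
Why: classical two-electron oxidation of a catechol to the o-quinone by Ag2O under neutral, anhydrous conditions, and the methoxy group makes this quinone long-lived enough to be handled in solution.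

Step 3
Reactants: 4 3-methoxy-1,2-benzoquinone; 2 (E)-1-(3,4,5-trimethoxyphenyl)buta-1,3-diene
Product: 6 (S)-6-methoxy-1-(3,4,5-trimethoxyphenyl)-1,4-dihydronaphthalene-7,8-diol, via endo adduct 5 (not isolated)
Conditions: Cu(OTf)2 (10 mol%), t-Bu-box (11 mol%, ligand enantiomer chosen for (S)-6), 4 Å molecular sieves, 2 (1.5 equiv), CH2Cl2, −78 °C, slow addition of 4; then Et3N (20 mol%), −78 to 0 °C, argon
Reagents that add atoms: none
Why: Proposed new method: the two carbonyl oxygens of 4 bind divalent copper as a five-membered chelate that lowers the quinone LUMO, and the s-cis diene 2 adds suprafacially to the only unsubstituted ring double bond (quinone C5=C6) in a concerted, asynchronous (4+2) cycloaddition in which C4–C4a forms ahead of C1–C8a; catalytic Et3N then removes both ring-fusion hydrogens of 5 by double enolization (C8a–H next to the C8 carbonyl, C4a–H vinylogously to the C7 carbonyl), and aromatisation of ring A makes this irreversible. The closest known reaction types are the uncatalysed Diels–Alder additions of dienes to o-benzoquinones acting as carbon dienophiles, whose adducts enolise to dihydronaphthalenediols, and the bis(oxazoline)–Cu(OTf)2 catalysed cycloadditions of chelating 1,2-dicarbonyl and imide substrates; a chiral Lewis acid on an o-quinone dienophile has not been shown. Ring B is closed by intermolecular annulation, both new bonds being made in the one cycloaddition event, with four ring atoms from the diene and two from the quinone. C1 is the only stereocentre that outlasts enolization, and it is fixed jointly by the quinone face left open by the tert-butyl groups of the twofold-symmetric ligand in the square-planar chelate (the twofold axis makes both ways of binding the unsymmetrical quinone equivalent), by the endo orientation of the diene under the dione and by the E geometry of 2. Regioselectivity rests on the methoxy group, whose lone pair pushes electron density onto quinone C4 and C6 and into the remote carbonyl, so that C5 (the future C4a), the position at which soft nucleophiles add to this quinone, is the electrophilic end of the free double bond and pairs with the unsubstituted diene terminus that carries the larger HOMO coefficient. Periselectivity rests on chelation, which occupies the oxygen termini needed for the hetero-diene mode, and on the methoxy group, which blocks the other double bond and makes the quinone a poorer carbon diene, while slow addition of 4 to excess 2 in the cold keeps free quinone from oxidising the catechol product.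

Step 4
Reactants: 6 (S)-6-methoxy-1-(3,4,5-trimethoxyphenyl)-1,4-dihydronaphthalene-7,8-diol
Product: 7 (S)-7,8-bis(benzyloxy)-6-methoxy-1-(3,4,5-trimethoxyphenyl)-1,4-dihydronaphthalene
Conditions: BnBr (2.5 equiv), K2CO3, DMF, rt, argon
Reagents that add atoms: benzyl bromide, BrCc1ccccc1
Why: Williamson ether synthesis on both phenoxides, with argon to prevent autoxidation of the catechol and a carbonate base too weak to move the skipped C2=C3 double bond or to touch C1–H.

Step 5
Reactants: 7 (S)-7,8-bis(benzyloxy)-6-methoxy-1-(3,4,5-trimethoxyphenyl)-1,4-dihydronaphthalene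
Product: 8 cis-fused dichlorocyclobutanone on C2–C3 (ring path C2–CCl2–C(=O)–C3) lying anti to the C1 aryl group
Conditions: Cl3CCOCl (slow addition), Zn–Cu couple, Et2O–DME, rt, ultrasound
Reagents that add atoms: trichloroacetyl chloride, ClC(Cl)(Cl)C(Cl)=O
Why: thermal ketene–alkene (2+2) cycloaddition of dichloroketene made in situ, suprafacial on the alkene so that the fusion is cis, and directed to the face opposite the C1 aryl group, which stands pseudoaxial on the boat-shaped ring B to escape the peri C8 benzyloxy group, so that C2 and C3 are set relative to C1.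

Step 6
Reactants: 8 cis-fused dichlorocyclobutanone
Product: 9 cis-fused cyclobutanone on C2–C3 (ring path C2–CH2–C(=O)–C3) lying anti to the C1 aryl group
Conditions: Zn dust, AcOH, rt to 50 °C
Reagents that add atoms: none
Why: reductive dechlorination of an α,α-dichloroketone through zinc enolates, which leaves benzyl ethers alone and cannot invert C3, because a trans-fused bicyclo[4.2.0] ketone would be far more strained.

Step 7
Reactants: 9 cis-fused cyclobutanone
Product: 10 trimethylsilyl enol ether (cyclobutene with ring path C2–CH=C(OSiMe3)–C3)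
Conditions: TMSCl then LDA (in situ quench), THF, −78 °C; non-aqueous work-up, used crude
Reagents that add atoms: chlorotrimethylsilane, C[Si](C)(C)Cl
Why: kinetic enolate formation with immediate O-silylation takes the CH2 proton, since enolization toward C3 would place a double bond at the fusion of the four- and six-membered rings.

Step 8
Reactants: 10 trimethylsilyl enol ether
Product: 13 cis-fused γ-butyrolactone on C2–C3 (ring path C2–CH2–O–C(=O)–C3) lying anti to the C1 aryl group, via formyl acid 11 (not isolated), via hydroxy acid 12 (not isolated)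
Conditions: O3, CH2Cl2–MeOH, Sudan Red 7B as end-point indicator, −78 °C; then NaBH4, −78 °C to rt; acidic aqueous work-up
Reagents that add atoms: ozone, [O-][O+]=O
Why: ozonolysis of a silyl enol ether with reductive work-up, in which the enol ether is by far the most ozone-reactive site, the formyl group is reduced in the cold before C2 can epimerise, and the hydroxy acid closes to the cis-fused lactone, the more stable fusion on a tetralin.

Step 9
Reactants: 13 cis-fused γ-butyrolactone
Product: 14 (1S,2R,3S)-7,8-bis(benzyloxy)-2,3-bis(hydroxymethyl)-6-methoxy-1-(3,4,5-trimethoxyphenyl)tetralin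
Conditions: LiAlH4, THF, 0 °C to rt
Reagents that add atoms: none
Why: standard hydride reduction of a lactone to the 1,4-diol, fast enough that the α-carbon C3 is not epimerised and without effect on aryl ethers.

Step 10
Reactants: 14 (1S,2R,3S)-7,8-bis(benzyloxy)-2,3-bis(hydroxymethyl)-6-methoxy-1-(3,4,5-trimethoxyphenyl)tetralin
Product: 15 target, (1S,2R,3S)-2,3-bis(hydroxymethyl)-6-methoxy-1-(3,4,5-trimethoxyphenyl)tetralin-7,8-diol
Conditions: H2 (1 atm), Pd/C (10 wt%), EtOAc–EtOH, rt; filtered and concentrated under argon
Reagents that add atoms: none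
Why: hydrogenolysis of benzyl aryl ethers, with no other reducible group present, and it frees the air-sensitive catechol in a step whose work-up is only a filtration.

**Compound list**
1 | 3,4,5-trimethoxybenzaldehyde | COc1cc(C=O)cc(OC)c1OC | starting material
2 | (E)-1-(3,4,5-trimethoxyphenyl)buta-1,3-diene | C=C/C=C/c1cc(OC)c(OC)c(OC)c1 | intermediate
3 | 3-methoxycatechol | COc1cccc(O)c1O | starting material
4 | 3-methoxy-1,2-benzoquinone | COC1=CC=CC(=O)C1=O | intermediate
5 | endo adduct, (4aR,8R,8aS)-3-methoxy-8-(3,4,5-trimethoxyphenyl)-4a,5,8,8a-tetrahydronaphthalene-1,2-dione (cis-fused, the three methine hydrogens on one face) | COC1=C[C@H]2CC=C[C@@H](c3cc(OC)c(OC)c(OC)c3)[C@H]2C(=O)C1=O | intermediate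
6 | (S)-6-methoxy-1-(3,4,5-trimethoxyphenyl)-1,4-dihydronaphthalene-7,8-diol | COc1cc2c(c(O)c1O)[C@H](c1cc(OC)c(OC)c(OC)c1)C=CC2 | intermediate
7 | (S)-7,8-bis(benzyloxy)-6-methoxy-1-(3,4,5-trimethoxyphenyl)-1,4-dihydronaphthalene | COc1cc2c(c(OCc3ccccc3)c1OCc1ccccc1)[C@H](c1cc(OC)c(OC)c(OC)c1)C=CC2 | intermediate
8 | cis-fused dichlorocyclobutanone (C2–CCl2–C(=O)–C3), anti to the C1 aryl group | COc1cc2c(c(OCc3ccccc3)c1OCc1ccccc1)[C@H](c1cc(OC)c(OC)c(OC)c1)[C@H]1C(Cl)(Cl)C(=O)[C@H]1C2 | intermediate
9 | cis-fused cyclobutanone (C2–CH2–C(=O)–C3), anti to the C1 aryl group | COc1cc2c(c(OCc3ccccc3)c1OCc1ccccc1)[C@H](c1cc(OC)c(OC)c(OC)c1)[C@H]1CC(=O)[C@H]1C2 | intermediate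
10 | trimethylsilyl enol ether (C2–CH=C(OSiMe3)–C3) | COc1cc2c(c(OCc3ccccc3)c1OCc1ccccc1)[C@H](c1cc(OC)c(OC)c(OC)c1)[C@H]1C=C(O[Si](C)(C)C)[C@H]1C2 | intermediate
11 | formyl acid, (1S,2R,3S)-2-formyl-tetralin-3-carboxylic acid with the substituents of 7 | COc1cc2c(c(OCc3ccccc3)c1OCc1ccccc1)[C@H](c1cc(OC)c(OC)c(OC)c1)[C@@H](C=O)[C@@H](C(=O)O)C2 | intermediate
12 | hydroxy acid, (1S,2R,3S)-2-(hydroxymethyl)-tetralin-3-carboxylic acid with the substituents of 7 | COc1cc2c(c(OCc3ccccc3)c1OCc1ccccc1)[C@H](c1cc(OC)c(OC)c(OC)c1)[C@@H](CO)[C@@H](C(=O)O)C2 | intermediate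
13 | cis-fused γ-butyrolactone (C2–CH2–O–C(=O)–C3), anti to the C1 aryl group | COc1cc2c(c(OCc3ccccc3)c1OCc1ccccc1)[C@H](c1cc(OC)c(OC)c(OC)c1)[C@H]1COC(=O)[C@H]1C2 | intermediate
14 | (1S,2R,3S)-7,8-bis(benzyloxy)-2,3-bis(hydroxymethyl)-6-methoxy-1-(3,4,5-trimethoxyphenyl)tetralin | COc1cc2c(c(OCc3ccccc3)c1OCc1ccccc1)[C@H](c1cc(OC)c(OC)c(OC)c1)[C@@H](CO)[C@@H](CO)C2 | intermediate
15 | (1S,2R,3S)-2,3-bis(hydroxymethyl)-6-methoxy-1-(3,4,5-trimethoxyphenyl)tetralin-7,8-diol | COc1cc2c(c(O)c1O)[C@H](c1cc(OC)c(OC)c(OC)c1)[C@@H](CO)[C@@H](CO)C2 | target

Total step count: 10. Longest linear sequence: 9 (steps 2 to 10 from 3, or step 1 and steps 3 to 10 from 1).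

**Steps most likely to fail**

Step 3. Possible failures:
- hetero-Diels–Alder addition through the quinone oxygens, or cycloaddition of the quinone as a carbon diene;
- redox exchange between unreacted quinone and the catechol as it forms;
- too little discrimination between the quinone faces or between endo and exo approach.

The fallback sets out from 4 and 2 and returns at 7. It gives up the chiral catalyst. The uncatalysed cycloaddition in CH2Cl2 at 0 °C to rt is the documented behaviour of simple o-benzoquinones toward acyclic dienes and should give the racemic cis-fused adduct F1. This is enolised with catalytic Et3N to the racemic catechol F2. Benzylation as in step 4 gives the racemic dibenzyl ether F3. Preparative chromatography on a polysaccharide chiral stationary phase then separates F3 into 7 and the (R)-dibenzyl ether F4, which is set aside.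

Step 5. Possible failures:
- slow cycloaddition at a hindered 1,2-disubstituted alkene;
- in that case, migration of the skipped double bond into conjugation or aromatisation of ring B under the influence of the zinc salts.

The fallback sets out from 7 and returns at 14, bypassing steps 5 to 9. The two carbons are brought in on boron instead of as a ketene.
- Alkoxide-catalysed syn-diboration (B2pin2, catalytic Cs2CO3, MeOH, THF, 70 °C), again from the face opposite the aryl group, should give the cis-2,3-bis(pinacolboronate) F5.
- Double Matteson homologation with LiCH2Cl (BrCH2Cl, n-BuLi, THF, −78 °C to rt), a 1,2-migration with retention at carbon, gives the cis-2,3-bis(pinacolborylmethyl)tetralin F6.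
- Oxidation with NaOH and H2O2 gives 14.

Step 8. Possible failures:
- attack of ozone on the two electron-rich arenes or on the benzyl ethers once the enol ether is consumed;
- epimerisation at the formyl-bearing carbon before reduction.

The fallback sets out from 10 and returns at 13. It replaces ozone by hydroxylation and acyloin cleavage.
- Catalytic OsO4 with N-methylmorpholine N-oxide in acetone–water hydroxylates the enol ether from the convex face and, after loss of the silyl group, gives the α-hydroxycyclobutanone F7.
- Pb(OAc)4 in MeOH–toluene at 0 °C cleaves it to the formyl methyl ester F8.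
- NaBH4 in MeOH at −40 °C gives the hydroxy methyl ester F9, which lactonises to 13 on acidic work-up.

**Further compounds**
F1 | step 3 | racemic cis-fused adduct, 3-methoxy-8-(3,4,5-trimethoxyphenyl)-4a,5,8,8a-tetrahydronaphthalene-1,2-dione | COC1=CC2CC=CC(c3cc(OC)c(OC)c(OC)c3)C2C(=O)C1=O
F2 | step 3 | racemic 6-methoxy-1-(3,4,5-trimethoxyphenyl)-1,4-dihydronaphthalene-7,8-diol | COc1cc2c(c(O)c1O)C(c1cc(OC)c(OC)c(OC)c1)C=CC2
F3 | step 3 | racemic 7,8-bis(benzyloxy)-6-methoxy-1-(3,4,5-trimethoxyphenyl)-1,4-dihydronaphthalene | COc1cc2c(c(OCc3ccccc3)c1OCc1ccccc1)C(c1cc(OC)c(OC)c(OC)c1)C=CC2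
F4 | step 3 | (R)-7,8-bis(benzyloxy)-6-methoxy-1-(3,4,5-trimethoxyphenyl)-1,4-dihydronaphthalene | COc1cc2c(c(OCc3ccccc3)c1OCc1ccccc1)[C@@H](c1cc(OC)c(OC)c(OC)c1)C=CC2
F5 | step 5 | cis-2,3-bis(pinacolboronate) of the tetralin, both boron atoms anti to the C1 aryl group | COc1cc2c(c(OCc3ccccc3)c1OCc1ccccc1)[C@H](c1cc(OC)c(OC)c(OC)c1)[C@@H](B1OC(C)(C)C(C)(C)O1)[C@@H](B1OC(C)(C)C(C)(C)O1)C2
F6 | step 5 | cis-2,3-bis(pinacolborylmethyl)tetralin, both CH2B groups anti to the C1 aryl group | COc1cc2c(c(OCc3ccccc3)c1OCc1ccccc1)[C@H](c1cc(OC)c(OC)c(OC)c1)[C@@H](CB1OC(C)(C)C(C)(C)O1)[C@@H](CB1OC(C)(C)C(C)(C)O1)C2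
F7 | step 8 | α-hydroxycyclobutanone (C2–CH(OH)–C(=O)–C3), hydroxyl on the convex face | COc1cc2c(c(OCc3ccccc3)c1OCc1ccccc1)[C@H](c1cc(OC)c(OC)c(OC)c1)[C@H]1[C@H](O)C(=O)[C@H]1C2
F8 | step 8 | formyl methyl ester (CHO on C2, CO2Me on C3, cis) | COc1cc2c(c(OCc3ccccc3)c1OCc1ccccc1)[C@H](c1cc(OC)c(OC)c(OC)c1)[C@@H](C=O)[C@@H](C(=O)OC)C2
F9 | step 8 | hydroxy methyl ester (CH2OH on C2, CO2Me on C3, cis) | COc1cc2c(c(OCc3ccccc3)c1OCc1ccccc1)[C@H](c1cc(OC)c(OC)c(OC)c1)[C@@H](CO)[C@@H](C(=O)OC)C2
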